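The earlier runs and the new flask were computed from invented constants, and the scatter is random.

A ratio of two readings was what I wanted from the oak and larch runs, to say when isomer of the product B would peak in a new flask charged with 0.30 M of starting material and 0.900 M of reagent.

| setting | oak | larch | flask |
|---|---|---|---|
| starting material | 0.15 M | 0.22 M | 0.30 M |
| reagent | 0.90 M | 0.90 M | 0.900 M |
| remark | run made earlier | run made earlier |  |
| time |  |  | 3.0 h |

| run | time / h | isomer of the product B / % | target / % | starting material / % |
|---|---|---|---|---|
| oak | 0.200 | 5.7 | 21.3 | 55.8 |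
| oak | 0.333 | 9.3 | 17.8 | 48.5 |
| oak | 0.500 | 11.6 | 15.3 | 41.3 |
| oak | 0.833 | 12.7 | 11.1 | 31.7 |
| oak | 1.33 | 11.1 | 8.3 | 23.5 |
| oak | 2.00 | 8.5 | 6.2 | 19.9 |
| oak | 4.00 | 4.0 | 4.3 | 12.6 |
| larch | 0.200 | 5.9 | 19.5 | 57.5 |
| larch | 0.333 | 9.3 | 18.5 | 50.0 |
| larch | 0.500 | 10.2 | 15.1 | 42.1 |
| larch | 0.833 | 11.1 | 10.7 | 33.5 |
| larch | 1.33 | 11.4 | 8.9 | 26.3 |
| larch | 2.00 | 8.1 | 6.6 | 21.5 |
| larch | 4.00 | 5.4 | 4.6 | 15.0 |

(readings scatter by 0.5 percentage points)

- the moment within 3.0 h at which there is most isomer of the product B
- the amount of isomer of the product B, in percent of the starting material charged, at that time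
- earliest time at which at least nineteen twentieths of that best amount are there
- latest time at which they still are

- the numbers in the tables scatter with a standard deviation of 0.5 percentage points
- a reading of starting material is of its free form alone

The first rung of the ladder was over before the first reading. In oak, target over starting material was 0.382 at 0.200 h and 0.341 at 4.00 h, a steady proportion, which I read as a pre-equilibrium. On the second rung the isomer of the product B caught up with target: in oak, isomer over target rose from 0.268 at 0.200 h to 1.34 at 1.33 h. The third rung lasted the whole run, with starting material in oak falling from 55.8% to 12.6%.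

I supposed that target and the isomer pass into each other, each flow going with its own amount. If nothing else makes or takes the isomer, then at one temperature it stops rising at one ratio to target, whatever the charge. Both runs stood near their highest isomer readings at 0.833 h, where the two summed read 1.09, and I took this reading as the turning ratio: isomer of the product B over target at the moment the isomer stops rising. Oak read 1.14 there and larch 1.04, close despite their different charges, so I put the peak of the new flask near 0.833 h too.

The forecast said 11.9% at 1 h, with a window from 0.67 h to 1.4 h, holding that “Going to 0.30 M should shift the peak slightly later and broaden it”. Its time was later than mine.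

The flask gave 11.8% at 0.821 h, with a window from 0.560 h to 1.19 h.

    starting material + reagent ⇌ target (K = 0.463 M⁻¹, k = 0.00740 M⁻¹ s⁻¹)
    target ⇌ isomer of the product B (K = 1.07, k = 4.83 × 10⁻⁴ s⁻¹)
    reagent + target → over-reaction product (k = 4.87 × 10⁻⁴ M⁻¹ s⁻¹)
    starting material → decomposition product (k = 4.86 × 10⁻⁶ s⁻¹)
    starting material + reagent ⇌ isomer of the product A (K = 2.71 M⁻¹, k = 2.46 × 10⁻⁴ M⁻¹ s⁻¹)

At its best time the flask held 11.8% of the isomer of the product B and 11.0% of target, a ratio of 1.07 beside the turning ratio of 1.09. The neighbour charged with 0.75 M of starting material held 5.10% of target at 3.00 h, so by the turning ratio its isomer would stop rising at 5.56% at that moment. It held more, 6.21%, so it was past its peak, and its highest amount had been 10.2%.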